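**Plan** (ring numbering of the target: O1, C2 quaternary, C3, C4, C5=C6, C7)

1. Cuts, in order: the C6–CH2 bond to the side chain (sp2–sp3 coupling); C7–H (acetal reduction); then C6 is excised as a dibromocarbene carbon, which contracts the oxepine to a 3,4-dihydro-2H-pyran; enol ether → lactol → terminal alkene; last, C2–CH2(COAr) (aldol to an α-keto ester).
2. Enabling feature: the allyl ether triad O1–C7H2–C6(R)=C5H, with the side chain on the central carbon C6, is the footprint of an oxygen-stabilised 2-bromoallyl cation, i.e. of a gem-dibromocyclopropane fused to a six-membered enol ether (temporary C5–C7 bond, absent from the target).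
3. Forward: keto ester + aryl enolsilane → tertiary alcohol (C2) → lactol → dihydropyran (six-membered ring) → 2-oxabicyclo[4.1.0]heptane → oxepine by ring expansion → 6-bromo-oxepine → Negishi coupling → ester cleavage and desilylation.
4. Stereochemistry: C2 (R), the only stereocentre, comes from a Cu(II)/(R,R)-t-Bu-box Mukaiyama aldol and is never part of a reacting bond afterwards; the E side-chain alkene comes from SeO2 oxidation of the E-methyl group of a prenyl unit.
5. Direct etherification of the tertiary alcohol onto an allylic C7 is avoided because the five-membered ring (5-exo) would close instead.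

Key step: step 8

Remark: Ar = 2,5-bis(tert-butyldimethylsilyloxy)phenyl and TBS = tert-butyldimethylsilyl throughout; the sense of induction in step 4 is assumed to follow that of the same catalyst family with pyruvate esters.

**Step 1**
Reactants: 1 5-bromopent-1-ene; 2 dimethyl oxalate
Product: 4 methyl 2-oxohept-6-enoate, via pent-4-enylmagnesium bromide 3 (not isolated)
Conditions: Mg, THF, rt; then added to 2 (2 equiv), THF/Et2O, −78 °C; aq. HCl quench
Reagents that add atoms: none
Why: Grignard acyl substitution on one ester group of the oxalate should stop at the α-keto ester because the magnesium hemiketal does not collapse at −78 °C.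

**Step 2**
Reactants: 5 1-(2,5-dihydroxyphenyl)ethan-1-one
Product: 6 1-[2,5-bis(tert-butyldimethylsilyloxy)phenyl]ethan-1-one
Conditions: TBSCl, imidazole, DMF, rt
Reagents that add atoms: tert-butyldimethylsilyl chloride, CC(C)(C)[Si](C)(C)Cl
Why: Imidazole-mediated O-silylation should mask both phenols as silyl ethers that tolerate Lewis acids, Pd and Zn and fall to fluoride at the end.

**Step 3**
Reactants: 6 1-[2,5-bis(tert-butyldimethylsilyloxy)phenyl]ethan-1-one
Product: 7 {1-[2,5-bis(tert-butyldimethylsilyloxy)phenyl]ethenyloxy}trimethylsilane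
Conditions: TMSOTf, Et3N, CH2Cl2, 0 °C
Reagents that add atoms: trimethylsilyl trifluoromethanesulfonate, C[Si](C)(C)OS(=O)(=O)C(F)(F)F
Why: Soft enolisation of the methyl ketone (silyl triflate/amine enol silane formation) should give the only possible enolsilane.

**Step 4**
Reactants: 4 methyl 2-oxohept-6-enoate; 7 {1-[2,5-bis(tert-butyldimethylsilyloxy)phenyl]ethenyloxy}trimethylsilane
Product: 9 methyl (2R)-2-(2-Ar-2-oxoethyl)-2-hydroxyhept-6-enoate, via trimethylsilyl ether 8 (not isolated)
Conditions: Cu(OTf)2 (10 mol %), (R,R)-t-Bu-box [2,2'-(propane-2,2-diyl)bis((4R)-4-tert-butyl-4,5-dihydrooxazole)] (11 mol %), THF, −78 °C; then 1 M HCl, THF, rt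
Reagents that add atoms: none
Why: In this catalytic enantioselective Mukaiyama aldol addition the keto ester should chelate square-planar Cu(II) through both carbonyl oxygens; the (S,S)-ligand is known to expose the si face of pyruvate esters, so the (R,R)-ligand should direct the enolsilane to the re face and set C2 as R.

**Step 5**
Reactants: 9 methyl (2R)-2-(2-Ar-2-oxoethyl)-2-hydroxyhept-6-enoate
Product: 12 methyl (2R)-2-(2-Ar-2-oxoethyl)-6-hydroxyoxane-2-carboxylate (anomer mixture), via vicinal diol 10 (not isolated), via hydroxy aldehyde 11 (not isolated)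
Conditions: OsO4 (cat.), NaIO4, 2,6-lutidine, dioxane/H2O, rt
Reagents that add atoms: osmium tetroxide, O=[Os](=O)(=O)=O; sodium periodate, [Na+].[O-]I(=O)(=O)=O
Why: Lemieux–Johnson cleavage of the terminal alkene should give a δ-hydroxy aldehyde that closes spontaneously to the six-membered lactol, whose anomeric centre is uncontrolled and removed in step 6.

**Step 6**
Reactants: 12 methyl (2R)-2-(2-Ar-2-oxoethyl)-6-hydroxyoxane-2-carboxylate
Product: 14 methyl (2R)-2-(2-Ar-2-oxoethyl)-3,4-dihydro-2H-pyran-2-carboxylate, via anomeric mesylate 13 (not isolated)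
Conditions: MsCl, Et3N, CH2Cl2, 0 → 40 °C
Reagents that add atoms: none
Why: Lactol dehydration by anomeric sulfonylation and amine-induced elimination (the standard lactol-to-glycal conversion) should give the endocyclic enol ether, with a base too weak to enolise the aryl ketone.

**Step 7**
Reactants: 14 methyl (2R)-2-(2-Ar-2-oxoethyl)-3,4-dihydro-2H-pyran-2-carboxylate
Product: 15 methyl (3R)-7,7-dibromo-3-(2-Ar-2-oxoethyl)-2-oxabicyclo[4.1.0]heptane-3-carboxylate (both cis-fused diastereomers)
Conditions: PhHgCBr3, benzene, 80 °C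
Reagents that add atoms: phenyl(tribromomethyl)mercury, BrC(Br)(Br)[Hg]c1ccccc1
Why: Thermal dibromocarbene transfer ([2+1] cycloaddition) to the electron-rich enol ether under neutral conditions should avoid the base-induced β-elimination of the enol-ether oxygen; the ring-fusion centres are uncontrolled because both are destroyed in step 8.

**Step 8**
Reactants: 15 methyl (3R)-7,7-dibromo-3-(2-Ar-2-oxoethyl)-2-oxabicyclo[4.1.0]heptane-3-carboxylate
Product: 16 methyl (2R)-7-acetoxy-6-bromo-2-(2-Ar-2-oxoethyl)-2,3,4,7-tetrahydrooxepine-2-carboxylate (C7 epimers)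
Conditions: AgOAc, NaOAc, toluene, 100 °C, dark
Reagents that add atoms: silver acetate, CC(=O)[O-].[Ag+]
Why: Silver(I) pulls off the endo bromide of 15 while the C1–C6 fusion bond opens in the disrotatory 2π-electrocyclic sense, so the three-membered ring unfolds into a cis,cis-2-bromoallyl cation spanning C7–C6–C5 of a seven-membered ring, which the ring oxygen stabilises as an oxocarbenium ion and acetate captures at C7. The closest known reaction type is the silver-promoted ring expansion of gem-dibromocyclopropanes fused to glycals and simple dihydropyrans to 2-acyloxy-3-bromo-tetrahydrooxepines. No ring is closed by bond formation: the oxepine arises because the zero-atom bridge of the 2-oxabicyclo[4.1.0]heptane is cut, which turns the six-membered ring into the seven-membered one with the former carbene carbon inserted as C6. The only new stereocentre is the acetal carbon C7, left uncontrolled because step 9 removes it, and C2 is not part of any reacting bond, so both cyclopropane diastereomers should converge. The step needs regioselectivity in two senses, both secured by the substrate: only the fusion bond can open because the cation must hold a cis double bond inside the ring and the adjacent oxygen makes this the bond that ionises, and acetate should add at C7 because the positive charge sits on the oxygen-bearing terminus and not on C5. Buffering with sodium acetate keeps the medium neutral, so the β-alkoxy ketone and the silyl ethers should survive.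

**Step 9**
Reactants: 16 methyl (2R)-7-acetoxy-6-bromo-2-(2-Ar-2-oxoethyl)-2,3,4,7-tetrahydrooxepine-2-carboxylate
Product: 17 methyl (2R)-6-bromo-2-(2-Ar-2-oxoethyl)-2,3,4,7-tetrahydrooxepine-2-carboxylate
Conditions: Et3SiH, TMSOTf (cat.), CH2Cl2, −78 → −40 °C
Reagents that add atoms: none
Why: Ionic hydrogenation of the anomeric allylic acetate should deliver hydride to the oxocarbenium carbon C7, the usual outcome for anomeric acetates, at a temperature too low for reduction of the aryl ketone.

**Step 10**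
Reactants: 18 5-bromo-2-methylpent-2-ene
Product: 19 (2E)-5-bromo-2-methylpent-2-en-1-ol
Conditions: SeO2 (cat.), t-BuOOH, CH2Cl2, rt
Reagents that add atoms: selenium dioxide (oxygen carrier), O=[Se]=O; tert-butyl hydroperoxide (terminal oxidant), CC(C)(C)OO
Why: Selenium dioxide allylic oxidation (ene reaction then [2,3]-sigmatropic shift) of a trisubstituted alkene should attack the E-methyl group and so give the E-allylic alcohol.

**Step 11**
Reactants: 19 (2E)-5-bromo-2-methylpent-2-en-1-ol
Product: 20 {[(2E)-5-bromo-2-methylpent-2-en-1-yl]oxy}(tert-butyl)dimethylsilane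
Conditions: TBSCl, imidazole, DMF, rt
Reagents that add atoms: tert-butyldimethylsilyl chloride, CC(C)(C)[Si](C)(C)Cl
Why: Standard O-silylation should protect the allylic alcohol for organozinc formation without touching the primary bromide.

**Step 12**
Reactants: 17 methyl (2R)-6-bromo-2-(2-Ar-2-oxoethyl)-2,3,4,7-tetrahydrooxepine-2-carboxylate; 20 {[(2E)-5-bromo-2-methylpent-2-en-1-yl]oxy}(tert-butyl)dimethylsilane
Product: 22 methyl (2R)-2-(2-Ar-2-oxoethyl)-6-[(3E)-5-(tert-butyldimethylsilyloxy)-4-methylpent-3-en-1-yl]-2,3,4,7-tetrahydrooxepine-2-carboxylate, via alkylzinc bromide 21 (not isolated)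
Conditions: 20, Zn dust, I2 (cat.), DMA, 80 °C; then 17, PdCl2(dppf) (5 mol %), THF/DMA, 50 °C
Reagents that add atoms: none
Why: Negishi coupling of a primary alkylzinc halide with the alkenyl bromide should form the C6–CH2 bond under neutral conditions that ketone, ester and silyl ethers tolerate, the bidentate ligand suppressing β-hydride elimination.

**Step 13**
Reactants: 22 methyl (2R)-2-(2-Ar-2-oxoethyl)-6-[(3E)-5-(tert-butyldimethylsilyloxy)-4-methylpent-3-en-1-yl]-2,3,4,7-tetrahydrooxepine-2-carboxylate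
Product: 24 (2R)-2-(2-Ar-2-oxoethyl)-6-[(3E)-5-(tert-butyldimethylsilyloxy)-4-methylpent-3-en-1-yl]-2,3,4,7-tetrahydrooxepine-2-carboxylic acid, via trimethylstannyl ester 23 (not isolated)
Conditions: Me3SnOH, 1,2-dichloroethane, 80 °C; 5% aq. HCl work-up
Reagents that add atoms: trimethyltin hydroxide, C[Sn](C)(C)O
Why: Tin hydroxide ester hydrolysis transfers hydroxide to the activated α-alkoxy ester at near-neutral pH, so enolisation of the aryl ketone and the retro-oxa-Michael opening of the ring should not compete.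

**Step 14**
Reactants: 24 (2R)-2-(2-Ar-2-oxoethyl)-6-[(3E)-5-(tert-butyldimethylsilyloxy)-4-methylpent-3-en-1-yl]-2,3,4,7-tetrahydrooxepine-2-carboxylic acid
Product: 25 (2R)-2-[2-(2,5-dihydroxyphenyl)-2-oxoethyl]-6-[(3E)-5-hydroxy-4-methylpent-3-en-1-yl]-2,3,4,7-tetrahydrooxepine-2-carboxylic acid
Conditions: HF·pyridine, THF, 0 °C → rt
Reagents that add atoms: none
Why: Acidic fluoride desilylation should remove the two aryl and the one allylic silyl ether in one operation without base, which protects the β-alkoxy ketone and the hydroquinone.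

**Compound list**

1 | 5-bromopent-1-ene | C=CCCCBr | starting material
2 | dimethyl oxalate | COC(=O)C(=O)OC | starting material
3 | pent-4-enylmagnesium bromide | C=CCCC[Mg]Br | intermediate (not isolated)
4 | methyl 2-oxohept-6-enoate | C=CCCCC(=O)C(=O)OC | intermediate
5 | 1-(2,5-dihydroxyphenyl)ethan-1-one | CC(=O)c1cc(O)ccc1O | starting material
6 | 1-[2,5-bis(tert-butyldimethylsilyloxy)phenyl]ethan-1-one | CC(=O)c1cc(O[Si](C)(C)C(C)(C)C)ccc1O[Si](C)(C)C(C)(C)C | intermediate
7 | {1-[2,5-bis(tert-butyldimethylsilyloxy)phenyl]ethenyloxy}trimethylsilane | C=C(O[Si](C)(C)C)c1cc(O[Si](C)(C)C(C)(C)C)ccc1O[Si](C)(C)C(C)(C)C | intermediate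
8 | methyl (2R)-2-(2-Ar-2-oxoethyl)-2-(trimethylsilyloxy)hept-6-enoate | C=CCCC[C@@](CC(=O)c1cc(O[Si](C)(C)C(C)(C)C)ccc1O[Si](C)(C)C(C)(C)C)(C(=O)OC)O[Si](C)(C)C | intermediate (not isolated)
9 | methyl (2R)-2-(2-Ar-2-oxoethyl)-2-hydroxyhept-6-enoate | C=CCCC[C@@](CC(=O)c1cc(O[Si](C)(C)C(C)(C)C)ccc1O[Si](C)(C)C(C)(C)C)(C(=O)OC)O | intermediate
10 | methyl (2R)-2-(2-Ar-2-oxoethyl)-2,6,7-trihydroxyheptanoate (C6 epimers) | OCC(O)CCC[C@@](CC(=O)c1cc(O[Si](C)(C)C(C)(C)C)ccc1O[Si](C)(C)C(C)(C)C)(C(=O)OC)O | intermediate (not isolated)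
11 | methyl (2R)-2-(2-Ar-2-oxoethyl)-2-hydroxy-6-oxohexanoate | O=CCCC[C@@](CC(=O)c1cc(O[Si](C)(C)C(C)(C)C)ccc1O[Si](C)(C)C(C)(C)C)(C(=O)OC)O | intermediate (not isolated)
12 | methyl (2R)-2-(2-Ar-2-oxoethyl)-6-hydroxyoxane-2-carboxylate (anomers) | OC1CCC[C@@](CC(=O)c2cc(O[Si](C)(C)C(C)(C)C)ccc2O[Si](C)(C)C(C)(C)C)(C(=O)OC)O1 | intermediate
13 | methyl (2R)-2-(2-Ar-2-oxoethyl)-6-(methanesulfonyloxy)oxane-2-carboxylate | CS(=O)(=O)OC1CCC[C@@](CC(=O)c2cc(O[Si](C)(C)C(C)(C)C)ccc2O[Si](C)(C)C(C)(C)C)(C(=O)OC)O1 | intermediate (not isolated)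
14 | methyl (2R)-2-(2-Ar-2-oxoethyl)-3,4-dihydro-2H-pyran-2-carboxylate | C1=CCC[C@@](CC(=O)c2cc(O[Si](C)(C)C(C)(C)C)ccc2O[Si](C)(C)C(C)(C)C)(C(=O)OC)O1 | intermediate
15 | methyl (3R)-7,7-dibromo-3-(2-Ar-2-oxoethyl)-2-oxabicyclo[4.1.0]heptane-3-carboxylate (both cis-fused diastereomers) | BrC1(Br)C2CC[C@@](CC(=O)c3cc(O[Si](C)(C)C(C)(C)C)ccc3O[Si](C)(C)C(C)(C)C)(C(=O)OC)OC12 | intermediate
16 | methyl (2R)-7-acetoxy-6-bromo-2-(2-Ar-2-oxoethyl)-2,3,4,7-tetrahydrooxepine-2-carboxylate (C7 epimers) | CC(=O)OC1C(Br)=CCC[C@@](CC(=O)c2cc(O[Si](C)(C)C(C)(C)C)ccc2O[Si](C)(C)C(C)(C)C)(C(=O)OC)O1 | intermediate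
17 | methyl (2R)-6-bromo-2-(2-Ar-2-oxoethyl)-2,3,4,7-tetrahydrooxepine-2-carboxylate | BrC1=CCC[C@@](CC(=O)c2cc(O[Si](C)(C)C(C)(C)C)ccc2O[Si](C)(C)C(C)(C)C)(C(=O)OC)OC1 | intermediate
18 | 5-bromo-2-methylpent-2-ene | CC(C)=CCCBr | starting material
19 | (2E)-5-bromo-2-methylpent-2-en-1-ol | C/C(=C\CCBr)CO | intermediate
20 | {[(2E)-5-bromo-2-methylpent-2-en-1-yl]oxy}(tert-butyl)dimethylsilane | C/C(=C\CCBr)CO[Si](C)(C)C(C)(C)C | intermediate
21 | [(3E)-5-(tert-butyldimethylsilyloxy)-4-methylpent-3-en-1-yl]zinc bromide | C/C(=C\CC[Zn]Br)CO[Si](C)(C)C(C)(C)C | intermediate (not isolated)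
22 | methyl (2R)-2-(2-Ar-2-oxoethyl)-6-[(3E)-5-(tert-butyldimethylsilyloxy)-4-methylpent-3-en-1-yl]-2,3,4,7-tetrahydrooxepine-2-carboxylate | C/C(=C\CCC1=CCC[C@@](CC(=O)c2cc(O[Si](C)(C)C(C)(C)C)ccc2O[Si](C)(C)C(C)(C)C)(C(=O)OC)OC1)CO[Si](C)(C)C(C)(C)C | intermediate
23 | trimethylstannyl (2R)-2-(2-Ar-2-oxoethyl)-6-[(3E)-5-(tert-butyldimethylsilyloxy)-4-methylpent-3-en-1-yl]-2,3,4,7-tetrahydrooxepine-2-carboxylate | C/C(=C\CCC1=CCC[C@@](CC(=O)c2cc(O[Si](C)(C)C(C)(C)C)ccc2O[Si](C)(C)C(C)(C)C)(C(=O)O[Sn](C)(C)C)OC1)CO[Si](C)(C)C(C)(C)C | intermediate (not isolated)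
24 | (2R)-2-(2-Ar-2-oxoethyl)-6-[(3E)-5-(tert-butyldimethylsilyloxy)-4-methylpent-3-en-1-yl]-2,3,4,7-tetrahydrooxepine-2-carboxylic acid | C/C(=C\CCC1=CCC[C@@](CC(=O)c2cc(O[Si](C)(C)C(C)(C)C)ccc2O[Si](C)(C)C(C)(C)C)(C(=O)O)OC1)CO[Si](C)(C)C(C)(C)C | intermediate
25 | (2R)-2-[2-(2,5-dihydroxyphenyl)-2-oxoethyl]-6-[(3E)-5-hydroxy-4-methylpent-3-en-1-yl]-2,3,4,7-tetrahydrooxepine-2-carboxylic acid | C/C(=C\CCC1=CCC[C@@](CC(=O)c2cc(O)ccc2O)(C(=O)O)OC1)CO | target

**Summary**

Total steps: 14. Longest linear sequence: 11 steps (5 → 25 through steps 2–9 and 12–14).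

**Steps most likely to fail**

Step 8. The ionisation may not outrun decomposition: loss of HBr from the allyl cation to a bromodiene, acetate capture at C5 instead of C7, or thermal β-elimination of O1 from the β-alkoxy ketone. The fallback replaces ring expansion by ring-closing metathesis; it sets out from 9 and comes back at 22. A ruthenium hydride catalyst should move the terminal alkene of 9 by one position to give methyl (2R,5E)-2-(2-Ar-2-oxoethyl)-2-hydroxyhept-5-enoate F1. Palladium(0)-catalysed decarboxylative O-allylation of the tertiary alcohol (Tsuji–Trost type; Pd2(dba)3, dppb, THF, 60 °C) with tert-butyl 2-chloroprop-2-en-1-yl carbonate F2, itself made from 2-chloroprop-2-en-1-ol and Boc2O, should give the 2-chloroallyl ether F3. Ring-closing metathesis of F3 (second-generation ruthenium NHC benzylidene catalyst, toluene, 80 °C) should expel propene and close methyl (2R)-6-chloro-2-(2-Ar-2-oxoethyl)-2,3,4,7-tetrahydrooxepine-2-carboxylate F4. Negishi coupling of F4 with 21, using a palladium/biarylphosphine catalyst suited to alkenyl chlorides, would then give 22.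

Step 4. Facial selectivity may erode through a silyl-triflate-catalysed background addition, or turnover may be slow with the bulky ortho-silyloxy enolsilane. The fallback is a catalytic asymmetric carbonyl-ene reaction, which has no silyl-transfer pathway; it sets out from 6 and 4 and comes back at 12. Wittig methylenation of 6 (Ph3P=CH2, THF) should give 2-[2,5-bis(tert-butyldimethylsilyloxy)phenyl]propene F5. The ene reaction of F5 with 4 under [Cu((R,R)-t-Bu-box)](SbF6)2 (CH2Cl2, rt to 40 °C) should give methyl (2R)-2-(2-Ar-prop-2-en-1-yl)-2-hydroxyhept-6-enoate F6 through the same chelate and the same face. OsO4/NaIO4 cleavage of both alkenes of F6 through the tetraol F7 (not isolated) unveils the aryl ketone and the aldehyde together and gives 11, which closes to 12.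

Step 13. Retro-oxa-Michael opening of the ring (β-elimination of O1 after enolisation of the aryl ketone) or slow hydrolysis of the hindered ester may intervene. The fallback reverses the order of the last two operations; it sets out from 22 and comes back at 25. HF·pyridine in THF should give the methyl ester triol, methyl (2R)-2-[2-(2,5-dihydroxyphenyl)-2-oxoethyl]-6-[(3E)-5-hydroxy-4-methylpent-3-en-1-yl]-2,3,4,7-tetrahydrooxepine-2-carboxylate F8. Saponification of F8 with LiOH (THF/H2O, argon, 0 °C) would then give 25; the ortho-phenoxide formed first should lower the acidity of the ketone α-CH2 and so disfavour the elimination.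

**Further compounds**

F1 | step 8 | methyl (2R,5E)-2-(2-Ar-2-oxoethyl)-2-hydroxyhept-5-enoate | C/C=C/CC[C@@](CC(=O)c1cc(O[Si](C)(C)C(C)(C)C)ccc1O[Si](C)(C)C(C)(C)C)(C(=O)OC)O
F2 | step 8 | tert-butyl 2-chloroprop-2-en-1-yl carbonate | C=C(Cl)COC(=O)OC(C)(C)C
F3 | step 8 | methyl (2R,5E)-2-(2-Ar-2-oxoethyl)-2-[(2-chloroprop-2-en-1-yl)oxy]hept-5-enoate | C/C=C/CC[C@@](CC(=O)c1cc(O[Si](C)(C)C(C)(C)C)ccc1O[Si](C)(C)C(C)(C)C)(C(=O)OC)OCC(Cl)=C
F4 | step 8 | methyl (2R)-6-chloro-2-(2-Ar-2-oxoethyl)-2,3,4,7-tetrahydrooxepine-2-carboxylate | ClC1=CCC[C@@](CC(=O)c2cc(O[Si](C)(C)C(C)(C)C)ccc2O[Si](C)(C)C(C)(C)C)(C(=O)OC)OC1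
F5 | step 4 | 2-[2,5-bis(tert-butyldimethylsilyloxy)phenyl]propene | C=C(C)c1cc(O[Si](C)(C)C(C)(C)C)ccc1O[Si](C)(C)C(C)(C)C
F6 | step 4 | methyl (2R)-2-(2-Ar-prop-2-en-1-yl)-2-hydroxyhept-6-enoate | C=CCCC[C@@](CC(=C)c1cc(O[Si](C)(C)C(C)(C)C)ccc1O[Si](C)(C)C(C)(C)C)(C(=O)OC)O
F7 | step 4 | methyl (2R)-2-(2-Ar-2,3-dihydroxypropyl)-2,6,7-trihydroxyheptanoate (epimer mixture, not isolated) | OCC(O)CCC[C@@](CC(O)(CO)c1cc(O[Si](C)(C)C(C)(C)C)ccc1O[Si](C)(C)C(C)(C)C)(C(=O)OC)O
F8 | step 13 | methyl (2R)-2-[2-(2,5-dihydroxyphenyl)-2-oxoethyl]-6-[(3E)-5-hydroxy-4-methylpent-3-en-1-yl]-2,3,4,7-tetrahydrooxepine-2-carboxylate | C/C(=C\CCC1=CCC[C@@](CC(=O)c2cc(O)ccc2O)(C(=O)OC)OC1)CO
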